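A direct plan would lithiate 5,7,8-trimethoxychromone A1 at C2, add the anion to 2,3-dimethoxy-1,4-benzoquinone A2, reductively aromatise the adduct to the 5-O-methyl ether of the target, A3, and cleave the 5-OMe of A3 with BCl3.
Its weakest steps would be:
- the C2 metalation of A1: a 2-lithiochromone could open to the ynone phenoxide or add to unreacted A1, and the step would lack direct precedent;
- the union of lithiated A1 with A2: an organolithium could reduce the quinone by electron transfer or add 1,4, and Zn/AcOH would have to expel a tertiary OH without touching the enone of ring C;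
- the final O-demethylation of A3: it would add a step only to remove a methyl group carried from the start, and BCl3 could also attack the vicinal dimethoxy pairs of ring A and ring B.

The new route rests on the C4–C4a bond. Ring C would be closed last, at carbon, by Friedel–Crafts acylation within a (Z)-3-aryl-3-aryloxyacrylic acid that a ring A phenol and a ring B arylpropiolate give by conjugate addition (O1–C2). The step exploits that O1 sits on C8a, whose other ortho carbon C8 bears OMe: acylation can only reach C4a, which is also flanked by the 5-oxygen and para to 7-OMe. The 5-OH enters as a formyl group and is unmasked by Baeyer–Villiger oxidation, so O5 is never methylated, no chromone is metalated and no quinone is used; the key step delivers the target with both phenols free.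

Key step: step 6

Assumption: 3-hydroxy-4,5-dimethoxybenzaldehyde, 2,3-dimethoxyphenol and methyl propiolate are taken as commercial; the conjugate addition may give some (E)-isomer beside the (Z)-isomer drawn, and both would serve, since the geometry equilibrates in the acid of the key step.

Step 1
Reactants: 1 2,3-dimethoxyphenol
Product: 2 4-iodo-2,3-dimethoxyphenol
Conditions: NIS (1.05 equiv), TsOH·H2O (0.1 equiv), MeCN, −20 → 0 °C, dark
Reagents that add atoms: N-iodosuccinimide, O=C1CCC(=O)N1I
Why: Electrophilic aromatic iodination with acid-activated NIS should go to C4, which is para to the free OH (the strongest donor) and ortho to 3-OMe, the para position of a phenol being strongly preferred with this reagent pair.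

Step 2
Reactants: 2 4-iodo-2,3-dimethoxyphenol
Product: 3 4-iodo-2,3-dimethoxyphenyl 2,2-dimethylpropanoate (pivalate)
Conditions: PivCl (1.2 equiv), Et3N (1.5 equiv), DMAP (5 mol%), CH2Cl2, 0 → 23 °C
Reagents that add atoms: pivaloyl chloride, CC(C)(C)C(Cl)=O
Why: DMAP-catalysed O-acylation; the hindered pivalate keeps this phenol from acting as a Michael donor or deactivating the alkyne later, survives carbonate bases, and falls to the same hydroxide that cleaves the other esters in step 5.

Step 3
Reactants: 3 4-iodo-2,3-dimethoxyphenyl 2,2-dimethylpropanoate, 4 methyl propiolate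
Product: 5 methyl 3-[4-(2,2-dimethylpropanoyloxy)-2,3-dimethoxyphenyl]prop-2-ynoate
Conditions: PdCl2(PPh3)2 (3 mol%), CuI (6 mol%), K2CO3 (2 equiv), 4 (3 equiv, in portions), THF, 60 °C
Reagents that add atoms: none
Why: Sonogashira coupling of an aryl iodide with an alkyl propiolate, run with solid K2CO3 in place of an amine so that nothing adds to the propiolate, while the aryl pivalate is inert to the palladium catalyst.

Step 4
Reactants: 5 methyl 3-[4-(2,2-dimethylpropanoyloxy)-2,3-dimethoxyphenyl]prop-2-ynoate, 6 3-hydroxy-4,5-dimethoxybenzaldehyde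
Product: 7 methyl (2Z)-3-[4-(2,2-dimethylpropanoyloxy)-2,3-dimethoxyphenyl]-3-(5-formyl-2,3-dimethoxyphenoxy)prop-2-enoate
Conditions: Cs2CO3 (0.3 equiv), DMF, 50 °C
Reagents that add atoms: none
Why: Base-catalysed oxa-Michael addition of a phenoxide to an arylpropiolate forms O1–C2, anti addition placing ArO and CO2Me cis (Z); since the OH next to OMe is the only hydroxyl of 6, the oxygen that becomes O1 is fixed, and the substoichiometric base keeps the phenoxide concentration low enough to spare the hindered pivalate.

Step 5
Reactants: 7 methyl (2Z)-3-[4-(2,2-dimethylpropanoyloxy)-2,3-dimethoxyphenyl]-3-(5-formyl-2,3-dimethoxyphenoxy)prop-2-enoate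
Product: 9 (2Z)-3-(4-hydroxy-2,3-dimethoxyphenyl)-3-(5-hydroxy-2,3-dimethoxyphenoxy)prop-2-enoic acid, via aryl formate 8 (not isolated)
Conditions: mCPBA (1.3 equiv), CH2Cl2, 0 → 23 °C; evaporate; LiOH (10 equiv), THF/MeOH/H2O, 40 °C; then 1 M HCl, 0 °C, to pH 3
Reagents that add atoms: 3-chloroperoxybenzoic acid (mCPBA), OOC(=O)c1cccc(Cl)c1; lithium hydroxide (aqueous), [Li+].[OH-]
Why: Baeyer–Villiger (Dakin-type) oxidation, in which the aryl group carrying OMe para to the formyl group migrates in the Criegee adduct to give formate 8, while the ester-conjugated enol ether double bond is too electron-poor to be epoxidised at this temperature, followed by one saponification that removes the formyl, pivaloyl and methyl groups.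

Step 6
Reactants: 9 (2Z)-3-(4-hydroxy-2,3-dimethoxyphenyl)-3-(5-hydroxy-2,3-dimethoxyphenoxy)prop-2-enoic acid
Product: 10 5-hydroxy-2-(4-hydroxy-2,3-dimethoxyphenyl)-7,8-dimethoxy-4H-chromen-4-one (the target flavone)
Conditions: P2O5/MeSO3H (Eaton reagent, 1:10 w/w), 23 → 40 °C; then ice-water
Reagents that add atoms: none
Why: In P2O5/MeSO3H the carboxylic acid should be converted through its mixed anhydride into an acylium ion, which attacks the arene carbon ortho to the enol ether oxygen and loses a proton, an intramolecular Friedel–Crafts acylation that forms C4–C4a and gives the 4-pyranone directly. The closest known reaction type is the cyclodehydration of β-aryloxycinnamic acids to flavones (Ruhemann synthesis), together with the acylation of unprotected polyphenols by carboxylic acids in this medium, as used for hydroxyxanthones. Ring C is closed as a six-membered ring by 6-exo-dig attack of C4a on the acylium carbon C4, and no stereocentre is formed. The step needs site selectivity, which the substrate secures: of the two carbons ortho to O1, C8 is blocked by OMe, so only C4a can react, and it is the most nucleophilic carbon of the molecule (ortho to O1 and to the free 5-OH, para to 7-OMe), whereas closure onto ring B would need a five-membered ring at its one free ortho carbon, which only a single para OMe activates. It also needs the carboxyl cis to the aryloxy group, which the (Z)-acid has and which any (E)-isomer should reach in the acid by C3-protonation and rotation in the oxocarbenium ion. The two free phenols should tolerate the medium, and the moderate temperature should keep the aryl vinyl ether and the methyl ethers intact.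

**Compound list**
1 | 2,3-dimethoxyphenol | COc1cccc(O)c1OC | starting material
2 | 4-iodo-2,3-dimethoxyphenol | COc1c(O)ccc(I)c1OC | intermediate
3 | 4-iodo-2,3-dimethoxyphenyl 2,2-dimethylpropanoate | COc1c(OC(=O)C(C)(C)C)ccc(I)c1OC | intermediate
4 | methyl propiolate (methyl prop-2-ynoate) | C#CC(=O)OC | starting material
5 | methyl 3-[4-(2,2-dimethylpropanoyloxy)-2,3-dimethoxyphenyl]prop-2-ynoate | COC(=O)C#Cc1ccc(OC(=O)C(C)(C)C)c(OC)c1OC | intermediate
6 | 3-hydroxy-4,5-dimethoxybenzaldehyde | COc1cc(C=O)cc(O)c1OC | starting material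
7 | methyl (2Z)-3-[4-(2,2-dimethylpropanoyloxy)-2,3-dimethoxyphenyl]-3-(5-formyl-2,3-dimethoxyphenoxy)prop-2-enoate (aryloxy and ester cis) | COC(=O)/C=C(\Oc1cc(C=O)cc(OC)c1OC)c1ccc(OC(=O)C(C)(C)C)c(OC)c1OC | intermediate
8 | methyl (2Z)-3-[4-(2,2-dimethylpropanoyloxy)-2,3-dimethoxyphenyl]-3-[5-(formyloxy)-2,3-dimethoxyphenoxy]prop-2-enoate | COC(=O)/C=C(\Oc1cc(OC=O)cc(OC)c1OC)c1ccc(OC(=O)C(C)(C)C)c(OC)c1OC | intermediate
9 | (2Z)-3-(4-hydroxy-2,3-dimethoxyphenyl)-3-(5-hydroxy-2,3-dimethoxyphenoxy)prop-2-enoic acid | OC(=O)/C=C(\Oc1cc(O)cc(OC)c1OC)c1ccc(O)c(OC)c1OC | intermediate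
10 | 5-hydroxy-2-(4-hydroxy-2,3-dimethoxyphenyl)-7,8-dimethoxy-4H-chromen-4-one (the target flavone, achiral) | COc1cc(O)c2c(=O)cc(-c3ccc(O)c(OC)c3OC)oc2c1OC | target

Total step count: 6
Longest linear sequence: 6 steps (1 → 2 → 3 → 5 → 7 → 9 → 10); 4 and 6 enter as commercial materials.

**Steps most likely to fail**

Step 6 (key step). In the strong acid the enol ether could be protonated at C3 and the C2–O1 bond cleaved, after which recombination would lose the regiochemical lock; the acylium ion could also close onto ring B. The fallback sets out from 9 and returns at 10, and moves the ring closure to an aprotic Lewis acid acylation of a protected acid chloride. Ac2O and pyridine, followed by aqueous work-up, would give (2Z)-3-[4-(acetyloxy)-2,3-dimethoxyphenyl]-3-[5-(acetyloxy)-2,3-dimethoxyphenoxy]prop-2-enoic acid F1. Oxalyl chloride with catalytic DMF in CH2Cl2 would give (2Z)-3-[4-(acetyloxy)-2,3-dimethoxyphenyl]-3-[5-(acetyloxy)-2,3-dimethoxyphenoxy]prop-2-enoyl chloride F2. SnCl4 in CH2Cl2 at −78 → 0 °C would close ring C without any protic acid to give 5-(acetyloxy)-2-[4-(acetyloxy)-2,3-dimethoxyphenyl]-7,8-dimethoxy-4H-chromen-4-one F3. K2CO3 in MeOH would then remove both acetates and return 10.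

Step 5. The peracid could epoxidise the enol ether double bond, or hydride could migrate in place of the aryl group and leave a benzoic acid. The fallback sets out from 1 and returns at 9; it brings in the 5-oxygen through boron, so that no aldehyde and no peracid are needed. Iridium-catalysed C–H borylation of 1 ([Ir(OMe)(cod)]2, dtbpy, B2pin2, THF, 80 °C; MeOH work-up) is sterically directed to C5, the only C–H without an ortho substituent, and would give 2,3-dimethoxy-5-(4,4,5,5-tetramethyl-1,3,2-dioxaborolan-2-yl)phenol F4. Conjugate addition of F4 to 5 under the conditions of step 4 would give methyl (2Z)-3-[4-(2,2-dimethylpropanoyloxy)-2,3-dimethoxyphenyl]-3-[2,3-dimethoxy-5-(4,4,5,5-tetramethyl-1,3,2-dioxaborolan-2-yl)phenoxy]prop-2-enoate F5. H2O2 and LiOH in THF/MeOH/H2O (0 → 40 °C, then 1 M HCl) would oxidise the C–B bond and hydrolyse both esters to 9.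

Step 1. Iodination could also take place at C6 (ortho to OH, para to 3-OMe) or twice, giving a mixture of regioisomers. The fallback sets out from 1 and returns at 2, and replaces electrophilic substitution by directed ortho-metalation. TIPSCl and imidazole in DMF would give (2,3-dimethoxyphenoxy)tri(propan-2-yl)silane F6. With n-BuLi and TMEDA in THF at 0 °C the bulky, non-directing silyl ether shields C6, so 3-OMe should guide lithiation to C4 and give [2,3-dimethoxy-4-tri(propan-2-yl)silyloxyphenyl]lithium F7. Iodine at −78 °C would give (4-iodo-2,3-dimethoxyphenoxy)tri(propan-2-yl)silane F8, and TBAF in THF would return 2.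

**Further compounds**
F1 | step 6 | (2Z)-3-[4-(acetyloxy)-2,3-dimethoxyphenyl]-3-[5-(acetyloxy)-2,3-dimethoxyphenoxy]prop-2-enoic acid | OC(=O)/C=C(\Oc1cc(OC(C)=O)cc(OC)c1OC)c1ccc(OC(C)=O)c(OC)c1OC
F2 | step 6 | (2Z)-3-[4-(acetyloxy)-2,3-dimethoxyphenyl]-3-[5-(acetyloxy)-2,3-dimethoxyphenoxy]prop-2-enoyl chloride | ClC(=O)/C=C(\Oc1cc(OC(C)=O)cc(OC)c1OC)c1ccc(OC(C)=O)c(OC)c1OC
F3 | step 6 | 5-(acetyloxy)-2-[4-(acetyloxy)-2,3-dimethoxyphenyl]-7,8-dimethoxy-4H-chromen-4-one | COc1cc(OC(C)=O)c2c(=O)cc(-c3ccc(OC(C)=O)c(OC)c3OC)oc2c1OC
F4 | step 5 | 2,3-dimethoxy-5-(4,4,5,5-tetramethyl-1,3,2-dioxaborolan-2-yl)phenol | COc1cc(B2OC(C)(C)C(C)(C)O2)cc(O)c1OC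
F5 | step 5 | methyl (2Z)-3-[4-(2,2-dimethylpropanoyloxy)-2,3-dimethoxyphenyl]-3-[2,3-dimethoxy-5-(4,4,5,5-tetramethyl-1,3,2-dioxaborolan-2-yl)phenoxy]prop-2-enoate | COC(=O)/C=C(\Oc1cc(B2OC(C)(C)C(C)(C)O2)cc(OC)c1OC)c1ccc(OC(=O)C(C)(C)C)c(OC)c1OC
F6 | step 1 | (2,3-dimethoxyphenoxy)tri(propan-2-yl)silane | COc1cccc(O[Si](C(C)C)(C(C)C)C(C)C)c1OC
F7 | step 1 | [2,3-dimethoxy-4-tri(propan-2-yl)silyloxyphenyl]lithium | [Li]c1ccc(O[Si](C(C)C)(C(C)C)C(C)C)c(OC)c1OC
F8 | step 1 | (4-iodo-2,3-dimethoxyphenoxy)tri(propan-2-yl)silane | Ic1ccc(O[Si](C(C)C)(C(C)C)C(C)C)c(OC)c1OC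
A1 | direct plan | 5,7,8-trimethoxy-4H-chromen-4-one | COc1cc(OC)c2c(=O)ccoc2c1OC
A2 | direct plan | 2,3-dimethoxy-1,4-benzoquinone | COC1=C(OC)C(=O)C=CC1=O
A3 | direct plan | 2-(4-hydroxy-2,3-dimethoxyphenyl)-5,7,8-trimethoxy-4H-chromen-4-one (5-O-methyl ether of the target) | COc1cc(OC)c2c(=O)cc(-c3ccc(O)c(OC)c3OC)oc2c1OC
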